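**Plan**

1. Ring lettering: ring A is the hydroxylated arene with its ether oxygen para to its CH2; ring B is the meta-disubstituted arene; ring C is the para-disubstituted arene; ring D is the hydroxylated arene with its ether oxygen meta to its CH2.
2. Retrosynthesis: both phenols are masked as methyl ethers and the ring B–CH2CH2–ring C bridge is taken back to CH=CH, which is cut into two aryl aldehydes (reductive carbonyl coupling). Next the CH2–aryl bond at ring D of the other bridge is cut (B-alkyl Suzuki–Miyaura coupling), then the two diaryl ether C–O bonds (SNAr).
3. Enabling feature: both carbons of the bridge to be closed are benzylic, one on ring B (meta to its ether oxygen) and one on ring C (para to its ether oxygen). Each can therefore be carried as a cyano carbon (which also activates ring C for SNAr) and unveiled as CHO; the two sit at the ends of an 18-atom chain hinged at two bent diaryl ethers.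
4. Forward: two SNAr etherifications give the ring C–O–ring D bromide and the ring B–O–ring A aldehyde. Methylenation and hydroboration/Suzuki coupling join rings A and D, nitrile-to-aldehyde reduction follows, and McMurry coupling closes the only new ring, the 20-membered macrocycle. Hydrogenation and O-demethylation finish the route.
5. Stereochemistry: the target has no stereocentre; the geometry of the macrocyclic alkene is erased by hydrogenation.

Key step: step 6

Remark: the ring size (20) is counted along the shortest path through the four arenes.

**Route**

Step 1
Reactants: 1 5-bromo-2-methoxyphenol; 2 4-fluorobenzonitrile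
Product: 3 4-(5-bromo-2-methoxyphenoxy)benzonitrile
Conditions: K2CO3, DMF, 120 °C
Reagents that add atoms: none
Why: Nucleophilic aromatic substitution (addition–elimination) in which the phenoxide of 1 displaces fluoride para to the activating cyano group, while the unactivated aryl bromide stays untouched.

Step 2
Reactants: 4 4-fluoro-3-methoxybenzaldehyde; 5 3-hydroxybenzonitrile
Product: 6 3-(4-formyl-2-methoxyphenoxy)benzonitrile
Conditions: Cs2CO3, DMSO, 110 °C
Reagents that add atoms: none
Why: Nucleophilic aromatic substitution in which the phenoxide of 5 displaces the fluoride para to the formyl group of 4, the meta cyano group of 5 serving only as the latent benzylic carbon of ring B.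

Step 3
Reactants: 6 3-(4-formyl-2-methoxyphenoxy)benzonitrile
Product: 7 3-(4-ethenyl-2-methoxyphenoxy)benzonitrile
Conditions: MePPh3Br, KOtBu, THF, 0 °C to rt
Reagents that add atoms: methyltriphenylphosphonium bromide, C[P+](c1ccccc1)(c1ccccc1)c1ccccc1.[Br-]
Why: Wittig methylenation, the non-stabilised ylide reacting with the aldehyde far faster than with the aryl nitrile, should give the styrene that donates the two carbons of the ring A–ring D bridge.

Step 4
Reactants: 7 3-(4-ethenyl-2-methoxyphenoxy)benzonitrile; 3 4-(5-bromo-2-methoxyphenoxy)benzonitrile
Product: 9 open-chain dinitrile 4-[5-(2-{4-(3-cyanophenoxy)-3-methoxyphenyl}ethyl)-2-methoxyphenoxy]benzonitrile, via B-alkyl-9-BBN adduct 8 (not isolated)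
Conditions: 9-BBN, THF, 0 °C to rt; then 3, PdCl2(dppf), aq. K3PO4, DMF, 60 °C
Reagents that add atoms: none
Why: Anti-Markovnikov hydroboration of the styrene with 9-BBN (much faster than reduction of aryl nitriles) followed by B-alkyl Suzuki–Miyaura coupling with aryl bromide 3 should join rings A and D through a CH2CH2 bridge already at the final oxidation level.

Step 5
Reactants: 9 open-chain dinitrile
Product: 11 dialdehyde 4-[5-(2-{4-(3-formylphenoxy)-3-methoxyphenyl}ethyl)-2-methoxyphenoxy]benzaldehyde, via bis(N-diisobutylalumino)aldimine 10 (not isolated)
Conditions: i-Bu2AlH, CH2Cl2, −78 to 0 °C; then aq. HCl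
Reagents that add atoms: water, O
Why: Partial reduction of both aryl nitriles with i-Bu2AlH stops at the N-aluminoaldimine, which resists further hydride addition and is hydrolysed to the aldehyde on acidic work-up (nitrile-to-aldehyde reduction).

Step 6
Reactants: 11 dialdehyde
Product: 13 macrocyclic stilbene (di-O-methyl ether of the target having CH=CH between rings B and C; E/Z mixture), via macrocyclic dichlorotitanium pinacolate 12 (not isolated)
Conditions: TiCl4, Zn, pyridine, THF, reflux; 11 added slowly by syringe pump (high dilution)
Reagents that add atoms: none
Why: Low-valent titanium made from TiCl4 and Zn transfers one electron to each formyl group, the two ketyl radicals couple carbon to carbon on the metal to give the titanium pinacolate 12, and a second reducing equivalent deoxygenates 12 to the alkene, driven by the strength of the Ti–O bonds. The closest known reaction type is the intramolecular McMurry coupling of dialdehydes to macrocyclic stilbenes and cyclophane alkenes. The only ring closed is the 20-membered macrocycle, formed by end-to-end closure of a chain whose formyl carbons are 18 atoms apart, with both C=O bonds outside the new ring (exo closure at both trigonal carbons). No stereocentre is created, and the alkene geometry is irrelevant because step 7 saturates it. The step needs ring closure to win over intermolecular coupling, which slow addition of 11 to excess reagent at high dilution should secure, helped by the two bent diaryl ether hinges, the meta linkage of ring B and the flexible saturated bridge between rings A and D. Chemoselectivity is not an issue because the two formyl groups are the only reducible functions left, the aryl methyl ethers and diaryl ethers being inert.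

Step 7
Reactants: 13 macrocyclic stilbene
Product: 14 macrocyclic di-O-methyl ether of the target (saturated CH2CH2 bridge between rings B and C)
Conditions: H2 (1 atm), 10% Pd/C, EtOAc, rt
Reagents that add atoms: none
Why: Heterogeneous catalytic hydrogenation should saturate the stilbene C=C of either geometry, the aryl methyl ethers and diaryl ethers being inert.

Step 8
Reactants: 14 macrocyclic di-O-methyl ether
Product: 15 target CNP0329842.0 (macrocyclic bis(bibenzyl) diphenol)
Conditions: BBr3, CH2Cl2, −78 °C to rt; then H2O
Reagents that add atoms: none
Why: Lewis acid-mediated O-demethylation of both aryl methyl ethers with BBr3, to which the diaryl ethers and bibenzyl bridges are stable, should release the two phenols on hydrolytic work-up.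

**Compound list**

1 | 5-bromo-2-methoxyphenol | COc1ccc(Br)cc1O | starting material
2 | 4-fluorobenzonitrile | N#Cc1ccc(F)cc1 | starting material
3 | 4-(5-bromo-2-methoxyphenoxy)benzonitrile | COc1ccc(Br)cc1Oc1ccc(C#N)cc1 | intermediate
4 | 4-fluoro-3-methoxybenzaldehyde | COc1cc(C=O)ccc1F | starting material
5 | 3-hydroxybenzonitrile | N#Cc1cccc(O)c1 | starting material
6 | 3-(4-formyl-2-methoxyphenoxy)benzonitrile | COc1cc(C=O)ccc1Oc1cccc(C#N)c1 | intermediate
7 | 3-(4-ethenyl-2-methoxyphenoxy)benzonitrile | COc1cc(C=C)ccc1Oc1cccc(C#N)c1 | intermediate
8 | B-alkyl-9-BBN adduct, 3-{4-[2-(9-borabicyclo[3.3.1]nonan-9-yl)ethyl]-2-methoxyphenoxy}benzonitrile (not isolated) | COc1cc(CCB2C3CCCC2CCC3)ccc1Oc1cccc(C#N)c1 | intermediate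
9 | open-chain dinitrile, 4-[5-(2-{4-(3-cyanophenoxy)-3-methoxyphenyl}ethyl)-2-methoxyphenoxy]benzonitrile | COc1cc(CCc2ccc(OC)c(Oc3ccc(C#N)cc3)c2)ccc1Oc1cccc(C#N)c1 | intermediate
10 | bis(N-diisobutylalumino)aldimine of 11 (not isolated) | COc1cc(CCc2ccc(OC)c(Oc3ccc(C=N[Al](CC(C)C)CC(C)C)cc3)c2)ccc1Oc1cccc(C=N[Al](CC(C)C)CC(C)C)c1 | intermediate
11 | dialdehyde, 4-[5-(2-{4-(3-formylphenoxy)-3-methoxyphenyl}ethyl)-2-methoxyphenoxy]benzaldehyde | COc1cc(CCc2ccc(OC)c(Oc3ccc(C=O)cc3)c2)ccc1Oc1cccc(C=O)c1 | intermediate
12 | macrocyclic dichlorotitanium pinacolate (tetravalent titanium 1,2-diolate spanning the ring B and ring C benzylic carbons; simplified drawing of the metal-bound pinacolate, diastereomer mixture, not isolated) | COc1cc2ccc1Oc1cccc(c1)C1O[Ti](Cl)(Cl)OC1c1ccc(cc1)Oc1cc(ccc1OC)CC2 | intermediate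
13 | macrocyclic stilbene, di-O-methyl ether of the target with CH=CH between rings B and C (E/Z mixture, geometry immaterial) | COc1cc2ccc1Oc1cccc(c1)C=Cc1ccc(cc1)Oc1cc(ccc1OC)CC2 | intermediate
14 | macrocyclic di-O-methyl ether of the target | COc1cc2ccc1Oc1cccc(c1)CCc1ccc(cc1)Oc1cc(ccc1OC)CC2 | intermediate
15 | CNP0329842.0, 20-membered bis(bibenzyl) diether diphenol (no stereocentre) | Oc1cc2ccc1Oc1cccc(c1)CCc1ccc(cc1)Oc1cc(ccc1O)CC2 | target

**Summary**

Total step count: 8. Longest linear sequence: 7 steps (steps 2 to 8, from 4 and 5).

**Steps most likely to fail**

Step 6. Intermolecular carbonyl coupling (oligomerisation) may outrun ring closure, or the reaction may stall at the pinacol stage because the macrocyclic alkene is strained. The fallback is an intramolecular Wurtz coupling, which forms the saturated bridge directly and never passes through the alkene. It sets out from 11: reduction with NaBH4 in MeOH/THF at 0 °C should give the bis(benzylic alcohol) F1, and PBr3 in CH2Cl2 at 0 °C should convert it into the bis(benzylic bromide) F2. Slow addition of F2 to Na with catalytic tetraphenylethylene in THF at high dilution should close the 20-membered ring by reductive sp3–sp3 coupling. The fallback comes back to the route at 14, so step 7 is no longer needed.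

Step 4. Oxidative addition of zerovalent palladium into the electron-rich aryl bromide may be slow, letting protodeboronation or β-hydride elimination of the alkylborane compete; partial reduction of a nitrile by 9-BBN is also possible. The fallback replaces the sp3–sp2 coupling by an sp2–sp2 Heck reaction plus alkene reduction. It sets out from 7 (with 3): Pd(OAc)2, P(o-tol)3, NaOAc, DMF, 110 °C should give the (E)-stilbene dinitrile F3. Diimide reduction (TsNHNH2, NaOAc, THF/H2O, reflux), which spares nitriles, should then give the bibenzyl, and the fallback comes back to the route at 9.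

Step 2. Addition–elimination may be sluggish, because the fluoroarene is activated by only one formyl group and carries a donating ortho methoxy group, and the cyanophenoxide is a weak nucleophile; the aldehyde may erode at the temperature needed. The fallback is a copper-catalysed Ullmann-type C–O coupling, which does not depend on activation by the formyl group. It sets out from 5, which is coupled with commercial 4-bromo-3-methoxybenzaldehyde (COc1cc(C=O)ccc1Br) using CuI, N,N-dimethylglycine and Cs2CO3 in dioxane at 100 °C. It comes back to the route at 6 and makes no new intermediate.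

**Further compounds**

F1 | step 6 | bis(benzylic alcohol), {4-[5-(2-{4-[3-(hydroxymethyl)phenoxy]-3-methoxyphenyl}ethyl)-2-methoxyphenoxy]phenyl}methanol | COc1cc(CCc2ccc(OC)c(Oc3ccc(CO)cc3)c2)ccc1Oc1cccc(CO)c1
F2 | step 6 | bis(benzylic bromide), 1-[3-(bromomethyl)phenoxy]-4-(2-{3-[4-(bromomethyl)phenoxy]-4-methoxyphenyl}ethyl)-2-methoxybenzene | COc1cc(CCc2ccc(OC)c(Oc3ccc(CBr)cc3)c2)ccc1Oc1cccc(CBr)c1
F3 | step 4 | (E)-stilbene dinitrile, 4-[5-((E)-2-{4-(3-cyanophenoxy)-3-methoxyphenyl}ethenyl)-2-methoxyphenoxy]benzonitrile | COc1cc(/C=C/c2ccc(OC)c(Oc3ccc(C#N)cc3)c2)ccc1Oc1cccc(C#N)c1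
F0 | step 2 | none | none
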